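The route rests on opening the cyclohexenol ring (C1 carbinol, C2=C3 alkene, C4 side-chain carbon, C5, C6) between C1 and C3. C4 lies γ to the C1 oxygen and cannot be set by conjugate addition to a six-membered enone, but it is the β-carbon of cyclopentanone. A catalytic 1,4-addition therefore fixes C4 and, through silylation, the enolate position; cyclopropanation adds the future C2. In the key step FeCl3 cleaves the C1–C3 bond of silyloxybicyclo[3.1.0]hexane 9, so that its five-membered ring (C1, C3, C4, C5, C6) grows into the six-membered enone 11 with C2=C3 in place. Separate chiral catalysts set C7, C1 and C9.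

Key step: step 6

Atom labels: ring C1–C6 as above; C7 is the side-chain CH(CH3) carbon, C8 the CH2 next to it, C9 the acetoxy-bearing carbon.

Assumption: the antipodes of the chiral ligands in steps 5 and 7 are assigned by analogy with simpler substrates; if the sense of induction is the opposite, the mirror-image ligand is used.

Step 1
Reactants: 1 cyclopent-2-en-1-one; 2 trimethyl(prop-2-yn-1-yloxy)silane
Product: 5 triethyl({(3R)-3-[(1E)-3-(trimethylsilyloxy)prop-1-en-1-yl]cyclopent-1-en-1-yl}oxy)silane, via alkenylzirconocene chloride 3 (not isolated), via zirconium enolate 4 (not isolated)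
Conditions: Cp2Zr(H)Cl, THF, rt; then 1, [Rh(cod)(MeCN)2]BF4 (5 mol %), (S)-BINAP, THF, rt; then MeLi, Et3SiCl, −78 °C
Reagents that add atoms: chlorotriethylsilane, CC[Si](Cl)(CC)CC
Why: Hydrozirconation gives the (E)-alkenylzirconocene, which should undergo rhodium–BINAP-catalysed asymmetric 1,4-addition (Hayashi–Miyaura type) to 1, the (S)-ligand delivering the alkenyl group to the enone face that makes C4 (R) in 5, and O-silylation of the enolate freezes the enol double bond between C1 and C3.

Step 2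
Reactants: 5 triethyl({(3R)-3-[(1E)-3-(trimethylsilyloxy)prop-1-en-1-yl]cyclopent-1-en-1-yl}oxy)silane
Product: 6 triethyl({(1S,4R,5R)-4-[(1E)-3-(trimethylsilyloxy)prop-1-en-1-yl]bicyclo[3.1.0]hexan-1-yl}oxy)silane
Conditions: Et2Zn, CH2I2, CH2Cl2, 0 °C
Reagents that add atoms: diiodomethane, ICI
Why: Simmons–Smith cyclopropanation (Furukawa variant) should take the electron-rich silyl enol ether in preference to the allylic-ether alkene and add anti to the C4 substituent, although both new stereocenters are erased in step 6.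

Step 3
Reactants: 6 triethyl({(1S,4R,5R)-4-[(1E)-3-(trimethylsilyloxy)prop-1-en-1-yl]bicyclo[3.1.0]hexan-1-yl}oxy)silane
Product: 7 (2E)-3-[(1R,2R,5S)-5-(triethylsilyloxy)bicyclo[3.1.0]hexan-2-yl]prop-2-en-1-ol
Conditions: K2CO3 (cat.), MeOH, 0 °C
Reagents that add atoms: none
Why: Base-catalysed methanolysis (silyl ether solvolysis) should remove the unhindered primary trimethylsilyl ether while the tertiary cyclopropyl triethylsilyl ether is kept.

Step 4
Reactants: 7 (2E)-3-[(1R,2R,5S)-5-(triethylsilyloxy)bicyclo[3.1.0]hexan-2-yl]prop-2-en-1-ol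
Product: 8 {[(1S,4R,5R)-4-[(1E)-3-bromoprop-1-en-1-yl]bicyclo[3.1.0]hexan-1-yl]oxy}triethylsilane
Conditions: CBr4, PPh3, 2,6-lutidine, CH2Cl2, 0 °C
Reagents that add atoms: tetrabromomethane, BrC(Br)(Br)Br
Why: Appel reaction, in which bromide displaces the primary allylic alkoxyphosphonium group by SN2 under buffered neutral conditions, so the (E)-alkene and the silyloxycyclopropane should survive.

Step 5
Reactants: 8 {[(1S,4R,5R)-4-[(1E)-3-bromoprop-1-en-1-yl]bicyclo[3.1.0]hexan-1-yl]oxy}triethylsilane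
Product: 9 {[(1S,4R,5R)-4-[(2R)-but-3-en-2-yl]bicyclo[3.1.0]hexan-1-yl]oxy}triethylsilane
Conditions: MeMgBr, CuBr·SMe2 (5 mol %), (S,S)-Taniaphos (C43H39FeNP2), CH2Cl2, −78 °C
Reagents that add atoms: methylmagnesium bromide, C[Mg]Br
Why: Copper-catalysed asymmetric allylic alkylation (SN2′) with a Grignard reagent, in which the chiral ferrocenyl diphosphine–copper complex should direct methyl to the γ-carbon and set C7 as (R) by catalyst control while forming the terminal vinyl group.

Step 6
Reactants: 9 {[(1S,4R,5R)-4-[(2R)-but-3-en-2-yl]bicyclo[3.1.0]hexan-1-yl]oxy}triethylsilane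
Product: 11 (4S)-4-[(2R)-but-3-en-2-yl]cyclohex-2-en-1-one, via β-chloro ketone 10 (not isolated)
Conditions: FeCl3, DMF, 0 °C to rt; then NaOAc, MeOH, reflux
Reagents that add atoms: none
Why: Single-electron oxidation of the silyloxycyclopropane by FeCl3 should give an oxygen-centred radical that undergoes β-scission of the ring-fusion bond C1–C3, turning the cyclopentane into a cyclohexanone with a secondary β-keto radical at C3, which takes chlorine from FeCl3 to give 10, and NaOAc then removes HCl by E1cB to give 11. The closest known reaction type is the FeCl3-mediated one-carbon ring expansion of 1-silyloxybicyclo[n.1.0]alkanes to cycloalk-2-enones. No ring is closed: the six-membered ring is released by cleaving the bond shared by the three- and five-membered rings. No stereocenter is created, and C4 and C7 are carried through because C4 is never a radical and is not enolised by NaOAc. The step needs cleavage of the internal and not the external cyclopropane bond, which strain release and formation of a secondary instead of a primary radical secure, and it needs the C3 radical to ignore the side-chain vinyl group, which is secured because only slow 4-exo or 5-endo closures are open to it. The position of chlorine β to the carbonyl fixes the new alkene at C2=C3.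

Step 7
Reactants: 11 (4S)-4-[(2R)-but-3-en-2-yl]cyclohex-2-en-1-one
Product: 12 (1S,4S)-4-[(2R)-but-3-en-2-yl]-1-methylcyclohex-2-en-1-ol
Conditions: AlMe3, [Rh(cod)Cl]2 (2.5 mol %), (R)-BINAP, THF, 0 °C to rt
Reagents that add atoms: trimethylaluminium, C[Al](C)C
Why: Rhodium–BINAP-catalysed enantioselective 1,2-addition of AlMe3 to a 4-substituted cyclohex-2-enone, in which catalyst control should place methyl on the carbonyl face syn to the C4 side chain and so give the C1 carbinol with OH trans to that chain, without conjugate addition.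

Step 8
Reactants: 12 (1S,4S)-4-[(2R)-but-3-en-2-yl]-1-methylcyclohex-2-en-1-ol
Product: 13 (4R)-4-[(1R,4S)-4-hydroxy-4-methylcyclohex-2-en-1-yl]pentanal
Conditions: CO/H2 (1:1, 10 bar), Rh(acac)(CO)2 (1 mol %), BIPHEPHOS, toluene, 60 °C
Reagents that add atoms: carbon monoxide, [C-]#[O+]
Why: Rhodium–bisphosphite-catalysed hydroformylation is linear-selective for the terminal alkene, helped by the branch at C7, and should leave the hindered ring alkene untouched.

Step 9
Reactants: 14 methyl 2-(triphenyl-λ5-phosphanylidene)acetate; 15 5-bromo-2-methylpent-2-ene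
Product: 17 methyl 6-methyl-2-(triphenyl-λ5-phosphanylidene)hept-5-enoate, via phosphonium bromide 16 (not isolated)
Conditions: NaI (cat.), EtOAc, reflux; then NaOH (aq), CH2Cl2
Reagents that add atoms: none
Why: C-alkylation of a stabilised phosphorus ylide by a primary alkyl halide (iodide formed in the flask) should give the α-substituted phosphonium salt, which hydroxide deprotonates to the stabilised ylide.

Step 10
Reactants: 13 (4R)-4-[(1R,4S)-4-hydroxy-4-methylcyclohex-2-en-1-yl]pentanal; 17 methyl 6-methyl-2-(triphenyl-λ5-phosphanylidene)hept-5-enoate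
Product: 19 methyl (2E,4R,6R)-6-[(1R,4S)-4-hydroxy-4-methylcyclohex-2-en-1-yl]-2-(4-methylpent-3-en-1-yl)-4-[(phenylamino)oxy]hept-2-enoate, via α-anilinoxy aldehyde 18 (not isolated)
Conditions: L-proline (20 mol %), PhNO, DMSO, rt; then 17, 0 °C to rt
Reagents that add atoms: nitrosobenzene, O=Nc1ccccc1
Why: Proline enamine catalysis (α-aminoxylation, an O-selective nitroso aldol reaction) should set C9 as (R) through the carboxylic acid-directed transition state, and the stabilised ylide then traps the aldehyde in the flask by an (E)-selective Wittig reaction.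

Step 11
Reactants: 19 methyl (2E,4R,6R)-6-[(1R,4S)-4-hydroxy-4-methylcyclohex-2-en-1-yl]-2-(4-methylpent-3-en-1-yl)-4-[(phenylamino)oxy]hept-2-enoate
Product: 20 methyl (2E,4R,6R)-4-hydroxy-6-[(1R,4S)-4-hydroxy-4-methylcyclohex-2-en-1-yl]-2-(4-methylpent-3-en-1-yl)hept-2-enoate
Conditions: Cu(OAc)2 (30 mol %), MeOH, rt
Reagents that add atoms: none
Why: Copper diacetate-catalysed cleavage of the weak N–O bond of the O-alkyl-N-phenylhydroxylamine should release the allylic alcohol without touching the enoate or C9, and the (E)-geometry keeps the ester away from the new hydroxyl so that no lactone forms.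

Step 12
Reactants: 20 methyl (2E,4R,6R)-4-hydroxy-6-[(1R,4S)-4-hydroxy-4-methylcyclohex-2-en-1-yl]-2-(4-methylpent-3-en-1-yl)hept-2-enoate
Product: 21 methyl (2E,4R,6R)-4-acetoxy-6-[(1R,4S)-4-hydroxy-4-methylcyclohex-2-en-1-yl]-2-(4-methylpent-3-en-1-yl)hept-2-enoate
Conditions: Ac2O, pyridine, DMAP (cat.), CH2Cl2, 0 °C
Reagents that add atoms: acetic anhydride, CC(=O)OC(C)=O
Why: DMAP-catalysed acylation should esterify the secondary allylic alcohol selectively, since the tertiary C1 hydroxyl is too hindered to react at 0 °C.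

Compound list

1 | cyclopent-2-en-1-one | O=C1C=CCC1 | starting material
2 | trimethyl(prop-2-yn-1-yloxy)silane | C#CCO[Si](C)(C)C | starting material
3 | chlorobis(cyclopentadienyl)[(1E)-3-(trimethylsilyloxy)prop-1-en-1-yl]zirconium | C[Si](C)(C)OC/C=C/[Zr](Cl)(C1C=CC=C1)C1C=CC=C1 | intermediate (not isolated)
4 | chlorobis(cyclopentadienyl)zirconium (3R)-3-[(1E)-3-(trimethylsilyloxy)prop-1-en-1-yl]cyclopent-1-en-1-olate | C[Si](C)(C)OC/C=C/[C@H]1CCC(O[Zr](Cl)(C2C=CC=C2)C2C=CC=C2)=C1 | intermediate (not isolated)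
5 | triethyl({(3R)-3-[(1E)-3-(trimethylsilyloxy)prop-1-en-1-yl]cyclopent-1-en-1-yl}oxy)silane | CC[Si](CC)(CC)OC1=C[C@@H](/C=C/CO[Si](C)(C)C)CC1 | intermediate
6 | triethyl({(1S,4R,5R)-4-[(1E)-3-(trimethylsilyloxy)prop-1-en-1-yl]bicyclo[3.1.0]hexan-1-yl}oxy)silane | CC[Si](CC)(CC)O[C@@]12C[C@@H]1[C@@H](/C=C/CO[Si](C)(C)C)CC2 | intermediate
7 | (2E)-3-[(1R,2R,5S)-5-(triethylsilyloxy)bicyclo[3.1.0]hexan-2-yl]prop-2-en-1-ol | CC[Si](CC)(CC)O[C@@]12C[C@@H]1[C@@H](/C=C/CO)CC2 | intermediate
8 | {[(1S,4R,5R)-4-[(1E)-3-bromoprop-1-en-1-yl]bicyclo[3.1.0]hexan-1-yl]oxy}triethylsilane | CC[Si](CC)(CC)O[C@@]12C[C@@H]1[C@@H](/C=C/CBr)CC2 | intermediate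
9 | {[(1S,4R,5R)-4-[(2R)-but-3-en-2-yl]bicyclo[3.1.0]hexan-1-yl]oxy}triethylsilane | CC[Si](CC)(CC)O[C@@]12C[C@@H]1[C@@H]([C@H](C)C=C)CC2 | intermediate
10 | (4R)-4-[(2R)-but-3-en-2-yl]-3-chlorocyclohexan-1-one (both C3 epimers) | O=C1CC(Cl)[C@@H]([C@H](C)C=C)CC1 | intermediate (not isolated)
11 | (4S)-4-[(2R)-but-3-en-2-yl]cyclohex-2-en-1-one | O=C1C=C[C@@H]([C@H](C)C=C)CC1 | intermediate
12 | (1S,4S)-4-[(2R)-but-3-en-2-yl]-1-methylcyclohex-2-en-1-ol | C=C[C@@H](C)[C@@H]1C=C[C@@](C)(O)CC1 | intermediate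
13 | (4R)-4-[(1R,4S)-4-hydroxy-4-methylcyclohex-2-en-1-yl]pentanal | O=CCC[C@@H](C)[C@@H]1C=C[C@@](C)(O)CC1 | intermediate
14 | methyl 2-(triphenyl-λ5-phosphanylidene)acetate | COC(=O)C=P(c1ccccc1)(c1ccccc1)c1ccccc1 | starting material
15 | 5-bromo-2-methylpent-2-ene | CC(C)=CCCBr | starting material
16 | (1-methoxy-6-methyl-1-oxohept-5-en-2-yl)triphenylphosphonium bromide | COC(=O)C(CCC=C(C)C)[P+](c1ccccc1)(c1ccccc1)c1ccccc1.[Br-] | intermediate (not isolated)
17 | methyl 6-methyl-2-(triphenyl-λ5-phosphanylidene)hept-5-enoate | COC(=O)C(CCC=C(C)C)=P(c1ccccc1)(c1ccccc1)c1ccccc1 | intermediate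
18 | (2R,4R)-4-[(1R,4S)-4-hydroxy-4-methylcyclohex-2-en-1-yl]-2-[(phenylamino)oxy]pentanal | O=C[C@H](ONc1ccccc1)C[C@@H](C)[C@@H]1C=C[C@@](C)(O)CC1 | intermediate (not isolated)
19 | methyl (2E,4R,6R)-6-[(1R,4S)-4-hydroxy-4-methylcyclohex-2-en-1-yl]-2-(4-methylpent-3-en-1-yl)-4-[(phenylamino)oxy]hept-2-enoate | COC(=O)/C(=C/[C@@H](C[C@@H](C)[C@@H]1C=C[C@@](C)(O)CC1)ONc1ccccc1)CCC=C(C)C | intermediate
20 | methyl (2E,4R,6R)-4-hydroxy-6-[(1R,4S)-4-hydroxy-4-methylcyclohex-2-en-1-yl]-2-(4-methylpent-3-en-1-yl)hept-2-enoate | COC(=O)/C(=C/[C@@H](C[C@@H](C)[C@@H]1C=C[C@@](C)(O)CC1)O)CCC=C(C)C | intermediate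
21 | methyl (2E,4R,6R)-4-acetoxy-6-[(1R,4S)-4-hydroxy-4-methylcyclohex-2-en-1-yl]-2-(4-methylpent-3-en-1-yl)hept-2-enoate | COC(=O)/C(=C/[C@@H](C[C@@H](C)[C@@H]1C=C[C@@](C)(O)CC1)OC(C)=O)CCC=C(C)C | target

Total step count: 12
Longest linear sequence: 11 steps (steps 1 to 8 and 10 to 12); step 9 is a side branch.

Steps most likely to fail

Step 1. The zirconium enolate may be silylated slowly and equilibrate by proton transfer before it is trapped, so that the enol double bond leaves the C1–C3 position, or the rhodium cycle may stall with the zirconium reagent. The fallback replaces carbon delivery by hydride delivery. It sets out from 2 (through 3): palladium-catalysed cross-coupling of 3 with commercially available 3-bromocyclopent-2-en-1-one (Pd(PPh3)4, THF) would give the cross-conjugated dienone 3-[(1E)-3-(trimethylsilyloxy)prop-1-en-1-yl]cyclopent-2-en-1-one F1. Copper hydride-catalysed asymmetric 1,4-reduction (Cu(OAc)2, DTBM-SEGPHOS of the antipode that puts hydride on the face leading to (R)-configured C4, polymethylhydrosiloxane; then MeLi, Et3SiCl) would create C4 and release the enolate regiospecifically. The fallback comes back to the route at 5.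

Step 5. Direct SN2 substitution to the linear product may compete with the SN2′ path, and facial selectivity may be eroded next to the branched ring carbon. The fallback sets the methyl-bearing centre by a reagent-controlled epoxide opening. It sets out from 7: Sharpless asymmetric epoxidation (Ti(OiPr)4, D-(−)-diethyl tartrate, tBuOOH, CH2Cl2, −20 °C) would give the epoxy alcohol [(2R,3R)-3-[(1R,2S,5S)-5-(triethylsilyloxy)bicyclo[3.1.0]hexan-2-yl]oxiran-2-yl]methanol F2. AlMe3 (hexane/CH2Cl2, −20 °C) would open it at the carbon remote from the hydroxyl with inversion to give (2S,3S)-3-[(1R,2R,5S)-5-(triethylsilyloxy)bicyclo[3.1.0]hexan-2-yl]butane-1,2-diol F3. Thiocarbonyldiimidazole would convert the diol into (4S)-4-[(1S)-1-[(1R,2R,5S)-5-(triethylsilyloxy)bicyclo[3.1.0]hexan-2-yl]ethyl]-1,3-dioxolane-2-thione F4, and Corey–Winter olefination (P(OMe)3, heat) would form the vinyl group. The fallback comes back to the route at 9.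

Step 10. The α-anilinoxy aldehyde may decompose or epimerise at C9 during the slow Wittig reaction of the α-branched ylide, and a second aminoxylation may compete. The fallback separates the oxidation from the olefination. It sets out from 13: aminoxylation as in step 10 followed at once by NaBH4 would give (2R,4R)-4-[(1R,4S)-4-hydroxy-4-methylcyclohex-2-en-1-yl]-2-[(phenylamino)oxy]pentan-1-ol F5. N–O cleavage (Cu(OAc)2, MeOH) would give (2R,4R)-4-[(1R,4S)-4-hydroxy-4-methylcyclohex-2-en-1-yl]pentane-1,2-diol F6. Selective oxidation of the primary alcohol (TEMPO, PhI(OAc)2, CH2Cl2) would give (2R,4R)-2-hydroxy-4-[(1R,4S)-4-hydroxy-4-methylcyclohex-2-en-1-yl]pentanal F7, which would be condensed with ylide 17. The fallback comes back to the route at 20.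

Further compounds

F1 | step 1 | 3-[(1E)-3-(trimethylsilyloxy)prop-1-en-1-yl]cyclopent-2-en-1-one | O=C1C=C(/C=C/CO[Si](C)(C)C)CC1
F2 | step 5 | [(2R,3R)-3-[(1R,2S,5S)-5-(triethylsilyloxy)bicyclo[3.1.0]hexan-2-yl]oxiran-2-yl]methanol | CC[Si](CC)(CC)O[C@@]12C[C@@H]1[C@@H]([C@H]3O[C@@H]3CO)CC2
F3 | step 5 | (2S,3S)-3-[(1R,2R,5S)-5-(triethylsilyloxy)bicyclo[3.1.0]hexan-2-yl]butane-1,2-diol | CC[Si](CC)(CC)O[C@@]12C[C@@H]1[C@@H]([C@H](C)[C@H](O)CO)CC2
F4 | step 5 | (4S)-4-[(1S)-1-[(1R,2R,5S)-5-(triethylsilyloxy)bicyclo[3.1.0]hexan-2-yl]ethyl]-1,3-dioxolane-2-thione | CC[Si](CC)(CC)O[C@@]12C[C@@H]1[C@@H]([C@H](C)[C@H]3COC(=S)O3)CC2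
F5 | step 10 | (2R,4R)-4-[(1R,4S)-4-hydroxy-4-methylcyclohex-2-en-1-yl]-2-[(phenylamino)oxy]pentan-1-ol | OC[C@H](ONc1ccccc1)C[C@@H](C)[C@@H]1C=C[C@@](C)(O)CC1
F6 | step 10 | (2R,4R)-4-[(1R,4S)-4-hydroxy-4-methylcyclohex-2-en-1-yl]pentane-1,2-diol | OC[C@H](O)C[C@@H](C)[C@@H]1C=C[C@@](C)(O)CC1
F7 | step 10 | (2R,4R)-2-hydroxy-4-[(1R,4S)-4-hydroxy-4-methylcyclohex-2-en-1-yl]pentanal | O=C[C@H](O)C[C@@H](C)[C@@H]1C=C[C@@](C)(O)CC1
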